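## Retrosynthetic overview

1. The target comes from an exocyclic enone by Luche reduction (sets C7), the enone from a 7-ketone by α-methylenation at C8, and the (Z)-enoate side chain from a C9 vinyl group by B-alkyl Suzuki coupling with methyl (Z)-3-iodobut-2-enoate.
2. The C9-vinyl decalin comes from a bicyclic aldehyde made by intramolecular Diels–Alder reaction of an acyclic trienal (2-silyloxydiene plus (E)-3-methylenal). Rings A and B close in this one step (C5–C10 and C8–C9 bonds), and C5, C9 and C10 are set from C3.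
3. The trienal comes from an enone (Wittig) and an (E)-enoate (B-alkyl Suzuki with an (E)-enol triflate), both built on a (3R)-silyloxy alkenol from (S)-pantolactone, which supplies C3 and the gem-dimethyl carbon C4.

Assumption: (S)-pantolactone (L-pantolactone) is the purchasable chiral starting material, both butenoate coupling partners are made rather than bought, and positions in the text use labdane numbering (C1–C20).

## Route

Step 1
Reactants: 1 (S)-pantolactone [(3S)-3-hydroxy-4,4-dimethyloxolan-2-one]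
Product: 2 (3S)-3-[(tert-butyldimethylsilyl)oxy]-4,4-dimethyloxolan-2-one
Conditions: TBSCl, imidazole, DMF, 23 °C
Reagents that add atoms: tert-butyldimethylsilyl chloride, CC(C)(C)[Si](C)(C)Cl
Why: Imidazole-promoted O-silylation of the secondary alcohol leaves the bought stereocenter (future C3) untouched.

Step 2
Reactants: 2 (3S)-3-[(tert-butyldimethylsilyl)oxy]-4,4-dimethyloxolan-2-one
Product: 3 (3S)-3-[(tert-butyldimethylsilyl)oxy]-4,4-dimethyloxolan-2-ol (anomer mixture)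
Conditions: i-Bu2AlH (1.1 equiv), CH2Cl2, −78 °C; aq. KNaC4H4O6 (potassium sodium tartrate)
Reagents that add atoms: none
Why: Partial hydride reduction of the lactone stops at the lactol because the tetrahedral aluminate is stable at −78 °C, and the new hemiacetal center is lost in the next step.

Step 3
Reactants: 3 (3S)-3-[(tert-butyldimethylsilyl)oxy]-4,4-dimethyloxolan-2-ol
Product: 4 (3R)-3-[(tert-butyldimethylsilyl)oxy]-2,2-dimethylpent-4-en-1-ol
Conditions: Ph3PCH3Br (3.0 equiv), n-BuLi (2.9 equiv), THF, 0 °C; then 3, 0 → 23 °C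
Reagents that add atoms: methyltriphenylphosphonium bromide, C[P+](c1ccccc1)(c1ccccc1)c1ccccc1.[Br-]
Why: Wittig methylenation of the open hydroxy-aldehyde form of the lactol; the α-silyloxy C–H is screened by the neighbouring quaternary carbon, and the lithium alkoxide at low temperature disfavours 1,3-silyl migration.

Step 4
Reactants: 5 ethyl acetoacetate
Product: 6 ethyl (2E)-3-{[(trifluoromethyl)sulfonyl]oxy}but-2-enoate
Conditions: Tf2O, aq. Me4NOH, hexanes, 5 → 23 °C
Reagents that add atoms: trifluoromethanesulfonic anhydride, O=S(=O)(OS(=O)(=O)C(F)(F)F)C(F)(F)F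
Why: Biphasic O-triflation of the non-chelated tetramethylammonium enolate gives the (E)-enol triflate, whereas chelated lithium enolates give the Z isomer.

Step 5
Reactants: 4 (3R)-3-[(tert-butyldimethylsilyl)oxy]-2,2-dimethylpent-4-en-1-ol; 6 ethyl (2E)-3-{[(trifluoromethyl)sulfonyl]oxy}but-2-enoate
Product: 8 ethyl (2E,6R)-6-[(tert-butyldimethylsilyl)oxy]-8-hydroxy-3,7,7-trimethyloct-2-enoate, via alkylborane 7 (not isolated)
Conditions: 9-BBN-H (2.3 equiv), THF, 0 → 23 °C; then 6, Pd(dppf)Cl2 (5 mol %), K3PO4 (3 M aq.), DMF, 23 °C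
Reagents that add atoms: none
Why: Anti-Markovnikov hydroboration of the monosubstituted alkene (the free hydroxyl is borylated in passing) and B-alkyl Suzuki–Miyaura coupling with retention of the triflate geometry give the (E)-trisubstituted enoate, the future C9=C10 dienophile.

Step 6
Reactants: 8 ethyl (2E,6R)-6-[(tert-butyldimethylsilyl)oxy]-8-hydroxy-3,7,7-trimethyloct-2-enoate
Product: 9 ethyl (2E,6R)-6-[(tert-butyldimethylsilyl)oxy]-3,7,7-trimethyl-8-oxooct-2-enoate
Conditions: Dess–Martin periodinane, CH2Cl2, 0 → 23 °C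
Reagents that add atoms: none
Why: Dess–Martin oxidation of the neopentyl primary alcohol gives a non-enolisable aldehyde, so nothing can epimerise or over-oxidise.

Step 7
Reactants: 9 ethyl (2E,6R)-6-[(tert-butyldimethylsilyl)oxy]-3,7,7-trimethyl-8-oxooct-2-enoate
Product: 10 ethyl (2E,6R,8E)-6-[(tert-butyldimethylsilyl)oxy]-3,7,7-trimethyl-10-oxoundeca-2,8-dienoate
Conditions: Ph3P=CHC(O)CH3, PhMe, 90 °C
Reagents that add atoms: 1-(triphenylphosphoranylidene)propan-2-one, CC(=O)C=P(c1ccccc1)(c1ccccc1)c1ccccc1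
Why: Wittig olefination with a stabilised ylide gives the (E)-enone, which carries C6, C7 and C8.

Step 8
Reactants: 10 ethyl (2E,6R,8E)-6-[(tert-butyldimethylsilyl)oxy]-3,7,7-trimethyl-10-oxoundeca-2,8-dienoate
Product: 12 (2E,6R,8E)-6,10-bis[(tert-butyldimethylsilyl)oxy]-3,7,7-trimethylundeca-2,8,10-trien-1-ol, via silyl dienol ether 11 (not isolated)
Conditions: TBSOTf (1.05 equiv), Et3N (2.5 equiv), CH2Cl2, −78 → 0 °C; then i-Bu2AlH (3.5 equiv), −78 °C; aq. KNaC4H4O6
Reagents that add atoms: tert-butyldimethylsilyl trifluoromethanesulfonate, CC(C)(C)[Si](C)(C)OS(=O)(=O)C(F)(F)F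
Why: Soft enolisation and silylation of the methyl ketone (its only enolisable side, C4 being quaternary) gives the 2-silyloxydiene, and 1,2-reduction of the enoate by the aluminium hydride then gives the allylic alcohol.

Step 9
Reactants: 12 (2E,6R,8E)-6,10-bis[(tert-butyldimethylsilyl)oxy]-3,7,7-trimethylundeca-2,8,10-trien-1-ol
Product: 14 (1R,4aS,6R,8aR)-3,6-bis[(tert-butyldimethylsilyl)oxy]-5,5,8a-trimethyl-1,2,4a,5,6,7,8,8a-octahydronaphthalene-1-carbaldehyde, via trienal 13 (not isolated)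
Conditions: MnO2 (20 equiv), PhMe, 23 °C; filter; BHT (cat.), 0.01 M, 120 °C, sealed tube
Reagents that add atoms: none
Why: Allylic MnO2 oxidation followed by a thermal intramolecular Diels–Alder reaction closes both rings through a chair-like four-carbon tether with the C3 silyloxy group equatorial and the formyl group endo, which gives the trans ring fusion (C5, C10), while the (E)-enal geometry places the formyl group (C9) cis to the angular methyl.

Step 10
Reactants: 14 (1R,4aS,6R,8aR)-3,6-bis[(tert-butyldimethylsilyl)oxy]-5,5,8a-trimethyl-1,2,4a,5,6,7,8,8a-octahydronaphthalene-1-carbaldehyde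
Product: 15 (1S,4aS,6R,8aS)-3,6-bis[(tert-butyldimethylsilyl)oxy]-1-ethenyl-5,5,8a-trimethyl-1,2,4a,5,6,7,8,8a-octahydronaphthalene
Conditions: Ph3PCH3Br (1.5 equiv), NaN(SiMe3)2 (1.4 equiv), THF, −78 → 0 °C
Reagents that add atoms: methyltriphenylphosphonium bromide, C[P+](c1ccccc1)(c1ccccc1)c1ccccc1.[Br-]
Why: Wittig methylenation at low temperature converts the equatorial aldehyde into the vinyl group (C11=C12) without epimerising C9.

Step 11
Reactants: 16 methyl but-2-ynoate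
Product: 17 methyl (2Z)-3-iodobut-2-enoate
Conditions: NaI, AcOH, 115 °C
Reagents that add atoms: sodium iodide, [Na+].[I-]
Why: Conjugate hydroiodination of the ynoate proceeds by anti addition and gives the (Z)-β-iodo enoate.

Step 12
Reactants: 15 (1S,4aS,6R,8aS)-3,6-bis[(tert-butyldimethylsilyl)oxy]-1-ethenyl-5,5,8a-trimethyl-1,2,4a,5,6,7,8,8a-octahydronaphthalene; 17 methyl (2Z)-3-iodobut-2-enoate
Product: 19 methyl (2Z)-5-[(1R,4aS,6R,8aS)-3,6-bis[(tert-butyldimethylsilyl)oxy]-5,5,8a-trimethyl-1,2,4a,5,6,7,8,8a-octahydronaphthalen-1-yl]-3-methylpent-2-enoate, via alkylborane 18 (not isolated)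
Conditions: 9-BBN-H (1.5 equiv), THF, 23 °C; then 17, Pd(dppf)Cl2 (5 mol %), AsPh3 (10 mol %), Cs2CO3, DMF/H2O, 23 °C
Reagents that add atoms: none
Why: 9-BBN hydroborates the monosubstituted vinyl group much faster than the hindered trisubstituted silyl enol ether, and the B-alkyl Suzuki–Miyaura coupling retains the iodide geometry, giving the 13Z enoate.

Step 13
Reactants: 19 methyl (2Z)-5-[(1R,4aS,6R,8aS)-3,6-bis[(tert-butyldimethylsilyl)oxy]-5,5,8a-trimethyl-1,2,4a,5,6,7,8,8a-octahydronaphthalen-1-yl]-3-methylpent-2-enoate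
Product: 20 methyl (2Z)-5-[(1R,4aS,6R,8aS)-6-hydroxy-5,5,8a-trimethyl-3-oxodecahydronaphthalen-1-yl]-3-methylpent-2-enoate
Conditions: HF (48 % aq.)/MeCN 1:19, 0 → 23 °C
Reagents that add atoms: none
Why: Acidic fluoride desilylation cleaves the silyl enol ether to the C7 ketone and the secondary silyl ether to the C3 alcohol in one operation.

Step 14
Reactants: 20 methyl (2Z)-5-[(1R,4aS,6R,8aS)-6-hydroxy-5,5,8a-trimethyl-3-oxodecahydronaphthalen-1-yl]-3-methylpent-2-enoate
Product: 23 methyl (2Z)-5-[(1S,4aS,6R,8aR)-6-hydroxy-5,5,8a-trimethyl-2-methylidene-3-oxodecahydronaphthalen-1-yl]-3-methylpent-2-enoate, via Mannich base 21 (not isolated), via ammonium iodide 22 (not isolated)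
Conditions: LiN(i-Pr)2 (2.2 equiv), THF, −78 °C; Me2N=CH2+ I− (2.5 equiv), −78 → 0 °C; aq. work-up; MeI, CH2Cl2, 23 °C; then aq. NaHCO3
Reagents that add atoms: N,N-dimethylmethyleneiminium iodide (Eschenmoser's salt), C=[N+](C)C.[I-]
Why: Kinetic enolisation of the trans-fused 7-ketone occurs at C8 (C6 is screened by the axial C4 and C10 methyls), and a Mannich reaction followed by quaternisation and E1cB elimination installs the exocyclic methylene (α-methylenation).

Step 15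
Reactants: 23 methyl (2Z)-5-[(1S,4aS,6R,8aR)-6-hydroxy-5,5,8a-trimethyl-2-methylidene-3-oxodecahydronaphthalen-1-yl]-3-methylpent-2-enoate
Product: 24 methyl (2Z)-5-[(1S,3R,4aS,6R,8aR)-3,6-dihydroxy-5,5,8a-trimethyl-2-methylidenedecahydronaphthalen-1-yl]-3-methylpent-2-enoate
Conditions: NaBH4, CeCl3·7H2O, MeOH, −78 → −20 °C
Reagents that add atoms: none
Why: Luche 1,2-reduction of the enone with axial hydride delivery (anti to the angular methyl) on the locked trans-decalin gives the equatorial 7R allylic alcohol and leaves the enoate untouched.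

## Compound list

1 | (S)-pantolactone, (3S)-3-hydroxy-4,4-dimethyloxolan-2-one | CC1(C)COC(=O)[C@H]1O | starting material
2 | (3S)-3-[(tert-butyldimethylsilyl)oxy]-4,4-dimethyloxolan-2-one | CC1(C)COC(=O)[C@H]1O[Si](C)(C)C(C)(C)C | intermediate
3 | (3S)-3-[(tert-butyldimethylsilyl)oxy]-4,4-dimethyloxolan-2-ol (anomer mixture) | CC1(C)COC(O)[C@H]1O[Si](C)(C)C(C)(C)C | intermediate
4 | (3R)-3-[(tert-butyldimethylsilyl)oxy]-2,2-dimethylpent-4-en-1-ol | OCC(C)(C)[C@H](O[Si](C)(C)C(C)(C)C)C=C | intermediate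
5 | ethyl acetoacetate | CCOC(=O)CC(C)=O | starting material
6 | ethyl (2E)-3-{[(trifluoromethyl)sulfonyl]oxy}but-2-enoate | CCOC(=O)/C=C(\C)OS(=O)(=O)C(F)(F)F | intermediate
7 | 9-{(3R)-3-[(tert-butyldimethylsilyl)oxy]-5-[(9-borabicyclo[3.3.1]nonan-9-yl)oxy]-4,4-dimethylpentyl}-9-borabicyclo[3.3.1]nonane | C1CCC2CCCC1B2OCC(C)(C)[C@H](O[Si](C)(C)C(C)(C)C)CCB1C2CCCC1CCC2 | intermediate
8 | ethyl (2E,6R)-6-[(tert-butyldimethylsilyl)oxy]-8-hydroxy-3,7,7-trimethyloct-2-enoate | CCOC(=O)/C=C(\C)CC[C@@H](O[Si](C)(C)C(C)(C)C)C(C)(C)CO | intermediate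
9 | ethyl (2E,6R)-6-[(tert-butyldimethylsilyl)oxy]-3,7,7-trimethyl-8-oxooct-2-enoate | CCOC(=O)/C=C(\C)CC[C@@H](O[Si](C)(C)C(C)(C)C)C(C)(C)C=O | intermediate
10 | ethyl (2E,6R,8E)-6-[(tert-butyldimethylsilyl)oxy]-3,7,7-trimethyl-10-oxoundeca-2,8-dienoate | CCOC(=O)/C=C(\C)CC[C@@H](O[Si](C)(C)C(C)(C)C)C(C)(C)/C=C/C(C)=O | intermediate
11 | ethyl (2E,6R,8E)-6,10-bis[(tert-butyldimethylsilyl)oxy]-3,7,7-trimethylundeca-2,8,10-trienoate | CCOC(=O)/C=C(\C)CC[C@@H](O[Si](C)(C)C(C)(C)C)C(C)(C)/C=C/C(=C)O[Si](C)(C)C(C)(C)C | intermediate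
12 | (2E,6R,8E)-6,10-bis[(tert-butyldimethylsilyl)oxy]-3,7,7-trimethylundeca-2,8,10-trien-1-ol | OC/C=C(\C)CC[C@@H](O[Si](C)(C)C(C)(C)C)C(C)(C)/C=C/C(=C)O[Si](C)(C)C(C)(C)C | intermediate
13 | (2E,6R,8E)-6,10-bis[(tert-butyldimethylsilyl)oxy]-3,7,7-trimethylundeca-2,8,10-trienal | O=C/C=C(\C)CC[C@@H](O[Si](C)(C)C(C)(C)C)C(C)(C)/C=C/C(=C)O[Si](C)(C)C(C)(C)C | intermediate
14 | (1R,4aS,6R,8aR)-3,6-bis[(tert-butyldimethylsilyl)oxy]-5,5,8a-trimethyl-1,2,4a,5,6,7,8,8a-octahydronaphthalene-1-carbaldehyde (trans-fused; formyl, angular methyl and C6 silyloxy group on the same face) | C1C(O[Si](C)(C)C(C)(C)C)=C[C@@H]2C(C)(C)[C@H](O[Si](C)(C)C(C)(C)C)CC[C@@]2(C)[C@@H]1C=O | intermediate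
15 | (1S,4aS,6R,8aS)-3,6-bis[(tert-butyldimethylsilyl)oxy]-1-ethenyl-5,5,8a-trimethyl-1,2,4a,5,6,7,8,8a-octahydronaphthalene | C1C(O[Si](C)(C)C(C)(C)C)=C[C@@H]2C(C)(C)[C@H](O[Si](C)(C)C(C)(C)C)CC[C@@]2(C)[C@@H]1C=C | intermediate
16 | methyl but-2-ynoate | CC#CC(=O)OC | starting material
17 | methyl (2Z)-3-iodobut-2-enoate | COC(=O)/C=C(/C)I | intermediate
18 | 9-{2-[3,6-bis[(tert-butyldimethylsilyl)oxy]-5,5,8a-trimethyl-1,2,4a,5,6,7,8,8a-octahydronaphthalen-1-yl]ethyl}-9-borabicyclo[3.3.1]nonane (ring stereocenters as in 15) | C1C(O[Si](C)(C)C(C)(C)C)=C[C@@H]2C(C)(C)[C@H](O[Si](C)(C)C(C)(C)C)CC[C@@]2(C)[C@@H]1CCB1C2CCCC1CCC2 | intermediate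
19 | methyl (2Z)-5-[(1R,4aS,6R,8aS)-3,6-bis[(tert-butyldimethylsilyl)oxy]-5,5,8a-trimethyl-1,2,4a,5,6,7,8,8a-octahydronaphthalen-1-yl]-3-methylpent-2-enoate | C1C(O[Si](C)(C)C(C)(C)C)=C[C@@H]2C(C)(C)[C@H](O[Si](C)(C)C(C)(C)C)CC[C@@]2(C)[C@@H]1CC/C(C)=C\C(=O)OC | intermediate
20 | methyl (2Z)-5-[(1R,4aS,6R,8aS)-6-hydroxy-5,5,8a-trimethyl-3-oxodecahydronaphthalen-1-yl]-3-methylpent-2-enoate | C1C(=O)C[C@@H]2C(C)(C)[C@H](O)CC[C@@]2(C)[C@@H]1CC/C(C)=C\C(=O)OC | intermediate
21 | methyl (2Z)-5-{(1R,4aS,6R,8aS)-2-[(dimethylamino)methyl]-6-hydroxy-5,5,8a-trimethyl-3-oxodecahydronaphthalen-1-yl}-3-methylpent-2-enoate (C2 epimers) | CN(C)CC1C(=O)C[C@@H]2C(C)(C)[C@H](O)CC[C@@]2(C)[C@@H]1CC/C(C)=C\C(=O)OC | intermediate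
22 | N,N,N-trimethylammonium iodide of 21 (quaternised Mannich base, C2 epimers) | C[N+](C)(C)CC1C(=O)C[C@@H]2C(C)(C)[C@H](O)CC[C@@]2(C)[C@@H]1CC/C(C)=C\C(=O)OC.[I-] | intermediate
23 | methyl (2Z)-5-[(1S,4aS,6R,8aR)-6-hydroxy-5,5,8a-trimethyl-2-methylidene-3-oxodecahydronaphthalen-1-yl]-3-methylpent-2-enoate | C=C1C(=O)C[C@@H]2C(C)(C)[C@H](O)CC[C@@]2(C)[C@@H]1CC/C(C)=C\C(=O)OC | intermediate
24 | methyl (2Z)-5-[(1S,3R,4aS,6R,8aR)-3,6-dihydroxy-5,5,8a-trimethyl-2-methylidenedecahydronaphthalen-1-yl]-3-methylpent-2-enoate | C=C1[C@H](O)C[C@@H]2C(C)(C)[C@H](O)CC[C@@]2(C)[C@@H]1CC/C(C)=C\C(=O)OC | target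

## Step count and risks

Total step count: 15. Longest linear sequence: 13 (steps 1–3, 5–10, 12–15).

The three steps most likely to fail are the following.

**Step 9 (oxidation and cycloaddition).** The trienal 13 may decompose, or may cyclise with poor endo and facial selectivity; the equatorial preference of the C3 silyloxy group is only about 1 kcal/mol, so minor diastereomers are expected and must be separated. The fallback sets out from 10 and runs the cycloaddition at the more robust ester oxidation level. Enone 10 is silylated as in step 8 but worked up (aq. NaHCO3) so that 11 is isolated. Heating 11 (PhMe, BHT, 180 °C, sealed tube) gives ethyl (1R,4aS,6R,8aR)-3,6-bis[(tert-butyldimethylsilyl)oxy]-5,5,8a-trimethyl-1,2,4a,5,6,7,8,8a-octahydronaphthalene-1-carboxylate F1. Partial reduction of this hindered ester (i-Bu2AlH, 1.05 equiv, CH2Cl2, −78 °C) comes back to the route at 14.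

**Step 14 (α-methylenation).** Kinetic enolisation may not be clean for C8 over C6. The fallback sets out from 20 and uses thermodynamic control instead. Claisen condensation with methyl formate (NaOMe, THF, 0 → 23 °C) gives methyl (2Z)-5-[(1S,4aS,6R,8aR)-6-hydroxy-2-(hydroxymethylidene)-5,5,8a-trimethyl-3-oxodecahydronaphthalen-1-yl]-3-methylpent-2-enoate F2, formylated on the side remote from the ring fusion as is usual for trans-fused cyclohexanones of this type. Aqueous formaldehyde with K2CO3 (THF, 23 °C) then gives aldol addition and loss of formate (deformylative methylenation), coming back at 23.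

**Step 12 (hydroboration and coupling).** The basic aqueous coupling may hydrolyse the silyl enol ether or stall at transmetalation. The fallback sets out from 15 and couples under neutral conditions. Hydroboration–oxidation (9-BBN-H, THF; then NaBO3·4H2O) gives the primary alcohol 2-[3,6-bis[(tert-butyldimethylsilyl)oxy]-5,5,8a-trimethyl-1,2,4a,5,6,7,8,8a-octahydronaphthalen-1-yl]ethan-1-ol F3. Iodination (I2, PPh3, imidazole, CH2Cl2) gives the corresponding primary iodide F4. Zinc insertion (Zn dust, LiCl, THF) gives the alkylzinc iodide F5, and Negishi coupling with 17 (Pd(PPh3)4, THF, 23 °C) comes back at 19 with the Z geometry retained.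

## Further compounds

F1 | step 9 | ethyl (1R,4aS,6R,8aR)-3,6-bis[(tert-butyldimethylsilyl)oxy]-5,5,8a-trimethyl-1,2,4a,5,6,7,8,8a-octahydronaphthalene-1-carboxylate | C1C(O[Si](C)(C)C(C)(C)C)=C[C@@H]2C(C)(C)[C@H](O[Si](C)(C)C(C)(C)C)CC[C@@]2(C)[C@@H]1C(=O)OCC
F2 | step 14 | methyl (2Z)-5-[(1S,4aS,6R,8aR)-6-hydroxy-2-(hydroxymethylidene)-5,5,8a-trimethyl-3-oxodecahydronaphthalen-1-yl]-3-methylpent-2-enoate | OC=C1C(=O)C[C@@H]2C(C)(C)[C@H](O)CC[C@@]2(C)[C@@H]1CC/C(C)=C\C(=O)OC
F3 | step 12 | 2-[3,6-bis[(tert-butyldimethylsilyl)oxy]-5,5,8a-trimethyl-1,2,4a,5,6,7,8,8a-octahydronaphthalen-1-yl]ethan-1-ol (ring stereocenters as in 15) | C1C(O[Si](C)(C)C(C)(C)C)=C[C@@H]2C(C)(C)[C@H](O[Si](C)(C)C(C)(C)C)CC[C@@]2(C)[C@@H]1CCO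
F4 | step 12 | 1-(2-iodoethyl)-3,6-bis[(tert-butyldimethylsilyl)oxy]-5,5,8a-trimethyl-1,2,4a,5,6,7,8,8a-octahydronaphthalene (ring stereocenters as in 15) | C1C(O[Si](C)(C)C(C)(C)C)=C[C@@H]2C(C)(C)[C@H](O[Si](C)(C)C(C)(C)C)CC[C@@]2(C)[C@@H]1CCI
F5 | step 12 | {2-[3,6-bis[(tert-butyldimethylsilyl)oxy]-5,5,8a-trimethyl-1,2,4a,5,6,7,8,8a-octahydronaphthalen-1-yl]ethyl}zinc iodide (ring stereocenters as in 15) | C1C(O[Si](C)(C)C(C)(C)C)=C[C@@H]2C(C)(C)[C@H](O[Si](C)(C)C(C)(C)C)CC[C@@]2(C)[C@@H]1CC[Zn]I
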